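**Retrosynthetic overview**
- The only ring is formed last, by closing C1–C14 of the open C25 chain 14. C-1 reacts as an ester-bearing allyl-palladium cation and the C14=C15 olefin is the nucleophile. Boron leaves C-16 in place of the proton, which relays 16S to 14R.
- Compound 14 comes from a three-component conjunctive coupling (alkenylboronate 9, vinyl, isobutenyl). This step adds C-16 to C-19 and sets C-16.
- Compound 9 comes from cross-metathesis at the isopropylidene end of hydroxy ester 7.
- Compound 7 comes from syn borylation and methoxycarbonylation of enynol 5, which comes from farnesyl bromide and dilithiated but-2-yn-1-ol.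

Assumption: positions are numbered C-1 to C-19 along the geranylfarnesyl chain (C-1 is the ring CH2 next to the stereocentre C-14, C-3 is the ester-bearing carbon). On this numbering the target is (14R).

**Step 1**
Reactants: 1 (2E,6E)-farnesol
Product: 2 (2E,6E)-farnesyl bromide
Conditions: PBr3 (0.4 equiv), Et2O, 0 °C
Reagents that add atoms: phosphorus tribromide, BrP(Br)Br
Why: SN2 bromination of a primary allylic alcohol through its phosphite ester, which at 0 °C leaves both E olefins untouched and gives no allylic shift.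

**Step 2**
Reactants: 2 (2E,6E)-farnesyl bromide; 3 but-2-yn-1-ol
Product: 5 (6E,10E)-7,11,15-trimethylhexadeca-6,10,14-trien-2-yn-1-ol, via dilithiated but-2-yn-1-ol 4 (not isolated)
Conditions: 3, n-BuLi (2.1 equiv), TMEDA, THF, −78 to 0 °C; then 2, −78 °C to rt
Reagents that add atoms: none
Why: Propargylic dianion alkylation, in which the carbanion end of the O,C-dianion displaces the primary allylic bromide (SN2) and lays down C-1 to C-4 in one operation.

**Step 3**
Reactants: 5 (6E,10E)-7,11,15-trimethylhexadeca-6,10,14-trien-2-yn-1-ol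
Product: 6 (2Z,6E,10E)-7,11,15-trimethyl-3-(pinacolboryl)hexadeca-2,6,10,14-tetraen-1-ol
Conditions: B2pin2 (1.1 equiv), CuCl (5 mol %), PCy3 (6 mol %), NaOtBu (15 mol %), MeOH (2 equiv), toluene, rt
Reagents that add atoms: bis(pinacolato)diboron, CC1(C)OB(OC1(C)C)B1OC(C)(C)C(C)(C)O1
Why: Copper-catalysed syn protoboration of a propargylic alcohol touches only the alkyne and puts boron on the carbon remote from CH2OH, so H-2 and boron are cis and C-1 and C-4 are cis as in the target.

**Step 4**
Reactants: 6 (2Z,6E,10E)-7,11,15-trimethyl-3-(pinacolboryl)hexadeca-2,6,10,14-tetraen-1-ol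
Product: 7 methyl (2E)-4-hydroxy-2-[(3E,7E)-4,8,12-trimethyltrideca-3,7,11-trien-1-yl]but-2-enoate
Conditions: Pd(OAc)2 (5 mol %), PPh3 (10 mol %), p-benzoquinone (1.2 equiv), CO (1 atm), MeOH, rt
Reagents that add atoms: carbon monoxide, [C-]#[O+]; methanol, CO
Why: Oxidative alkoxycarbonylation of an alkenylboronate (transmetalation, CO insertion, methanolysis) replaces boron by CO2Me with retention, which fixes the ester trans to C-1.

**Step 5**
Reactants: 7 methyl (2E)-4-hydroxy-2-[(3E,7E)-4,8,12-trimethyltrideca-3,7,11-trien-1-yl]but-2-enoate; 8 isopropenylboronic acid pinacol ester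
Product: 9 methyl (2E)-4-hydroxy-2-[(3E,7E,11Z)-4,8-dimethyl-12-(pinacolboryl)trideca-3,7,11-trien-1-yl]but-2-enoate
Conditions: 8 (5 equiv), second-generation Hoveyda–Grubbs catalyst (5 mol %), CH2Cl2, 40 °C, argon sweep
Reagents that add atoms: none
Why: Olefin cross-metathesis, in which only the gem-dimethyl terminus is open enough to give the alkylidene (losing isobutene), and this then takes up 8 with the chain trans to the bulky boryl group.

**Step 6**
Reactants: 9 methyl (2E)-4-hydroxy-2-[(3E,7E,11Z)-4,8-dimethyl-12-(pinacolboryl)trideca-3,7,11-trien-1-yl]but-2-enoate; 10 vinylmagnesium bromide; 11 1-bromo-2-methylprop-1-ene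
Product: 13 methyl (2E)-4-hydroxy-2-[(3E,7E,11E,13S)-4,8,12,16-tetramethyl-13-(pinacolboryl)heptadeca-3,7,11,15-tetraen-1-yl]but-2-enoate, via vinyl boronate complex 12 (not isolated)
Conditions: 10 (2.1 equiv), THF, −40 to 0 °C; then NaOTf, Pd(OAc)2 (3 mol %), MandyPhos (3.6 mol %, the enantiomer that gives 16S), 11 (1.2 equiv), THF/DMSO, 40 °C
Reagents that add atoms: none
Why: Enantioselective conjunctive cross-coupling of a bis(alkenyl)borate, in which the isobutenyl-palladium species binds the unsubstituted vinyl group, the C-15 alkenyl group migrates from boron to C-16 with its geometry kept, and the chiral diphosphine sets C-16 as S.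

**Step 7**
Reactants: 13 methyl (2E)-4-hydroxy-2-[(3E,7E,11E,13S)-4,8,12,16-tetramethyl-13-(pinacolboryl)heptadeca-3,7,11,15-tetraen-1-yl]but-2-enoate
Product: 14 methyl (2E)-4-(methoxycarbonyloxy)-2-[(3E,7E,11E,13S)-4,8,12,16-tetramethyl-13-(pinacolboryl)heptadeca-3,7,11,15-tetraen-1-yl]but-2-enoate
Conditions: ClCO2Me (1.5 equiv), pyridine (3 equiv), CH2Cl2, 0 °C
Reagents that add atoms: methyl chloroformate, COC(=O)Cl
Why: O-acylation of the primary allylic alcohol under conditions that leave a pinacol allylboronate and C-16 untouched.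

**Step 8**
Reactants: 14 methyl (2E)-4-(methoxycarbonyloxy)-2-[(3E,7E,11E,13S)-4,8,12,16-tetramethyl-13-(pinacolboryl)heptadeca-3,7,11,15-tetraen-1-yl]but-2-enoate
Product: 15 methyl (1E,4R,7E,11E)-7,11-dimethyl-4-[(2E)-6-methylhepta-2,5-dien-2-yl]cyclotetradeca-1,7,11-triene-1-carboxylate
Conditions: 14 added over 12 h to Pd2(dba)3 (5 mol %), P(OPh)3 (20 mol %), THF, 50 °C, final 1 mM
Reagents that add atoms: none
Why: Proposed new method: zerovalent palladium ionises the carbonate to an ester-bearing allyl-palladium cation, CO2 and methoxide; the methoxide binds the pinacol boronate, and the activated C14=C15 olefin attacks the free CH2 terminus C-1 (remote from the ester) anti to the C16–B bond; boron then leaves as MeOBpin in place of the C-16 proton, so attack through the conformer with H-16 in the olefin plane turns 16S into 14R and gives the E C15=C16 olefin; the plain olefins cannot compete because their addition to an allyl-palladium cation is uphill and reversible, whereas boron loss is not, and the monodentate acceptor ligand is chosen to avoid the inner-sphere coupling at C-3 that chelating diphosphines favour; the closest known reaction types are the palladium-catalysed allyl–allyl cross-coupling of allylboronates with allylic carbonates and the anti-SE2' reactions of allylboronate complexes with carbon electrophiles.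

**Compound list**
1 | (2E,6E)-farnesol | CC(C)=CCC/C(C)=C/CC/C(C)=C/CO | starting material
2 | (2E,6E)-farnesyl bromide | CC(C)=CCC/C(C)=C/CC/C(C)=C/CBr | intermediate
3 | but-2-yn-1-ol | CC#CCO | starting material
4 | dilithiated but-2-yn-1-ol (O,C-dianion) | [Li+].[Li+].[CH2-]C#CC[O-] | intermediate
5 | (6E,10E)-7,11,15-trimethylhexadeca-6,10,14-trien-2-yn-1-ol | CC(C)=CCC/C(C)=C/CC/C(C)=C/CCC#CCO | intermediate
6 | (2Z,6E,10E)-7,11,15-trimethyl-3-(pinacolboryl)hexadeca-2,6,10,14-tetraen-1-ol | OC/C=C(B1OC(C)(C)C(C)(C)O1)\CC/C=C(C)/CC/C=C(C)/CCC=C(C)C | intermediate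
7 | methyl (2E)-4-hydroxy-2-[(3E,7E)-4,8,12-trimethyltrideca-3,7,11-trien-1-yl]but-2-enoate | OC/C=C(C(=O)OC)\CC/C=C(C)/CC/C=C(C)/CCC=C(C)C | intermediate
8 | isopropenylboronic acid pinacol ester | CC(=C)B1OC(C)(C)C(C)(C)O1 | starting material
9 | methyl (2E)-4-hydroxy-2-[(3E,7E,11Z)-4,8-dimethyl-12-(pinacolboryl)trideca-3,7,11-trien-1-yl]but-2-enoate | OC/C=C(C(=O)OC)\CC/C=C(C)/CC/C=C(C)/CC/C=C(C)/B1OC(C)(C)C(C)(C)O1 | intermediate
10 | vinylmagnesium bromide | C=C[Mg]Br | starting material
11 | 1-bromo-2-methylprop-1-ene | CC(C)=CBr | starting material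
12 | vinyl boronate complex of 9 (bromomagnesium alkoxide and borate) | Br[Mg+].Br[Mg+].[O-]C/C=C(C(=O)OC)\CC/C=C(C)/CC/C=C(C)/CC/C=C(C)/[B-]1(C=C)OC(C)(C)C(C)(C)O1 | intermediate
13 | methyl (2E)-4-hydroxy-2-[(3E,7E,11E,13S)-4,8,12,16-tetramethyl-13-(pinacolboryl)heptadeca-3,7,11,15-tetraen-1-yl]but-2-enoate (16S in chain numbering) | OC/C=C(C(=O)OC)\CC/C=C(C)/CC/C=C(C)/CC/C=C(C)/[C@H](CC=C(C)C)B1OC(C)(C)C(C)(C)O1 | intermediate
14 | methyl carbonate of 13 | COC(=O)OC/C=C(C(=O)OC)\CC/C=C(C)/CC/C=C(C)/CC/C=C(C)/[C@H](CC=C(C)C)B1OC(C)(C)C(C)(C)O1 | intermediate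
15 | methyl (1E,4R,7E,11E)-7,11-dimethyl-4-[(2E)-6-methylhepta-2,5-dien-2-yl]cyclotetradeca-1,7,11-triene-1-carboxylate | COC(=O)/C1=C/C[C@H](/C(C)=C/CC=C(C)C)CC/C(C)=C/CC/C(C)=C/CC1 | target

**Total step count:** 8. **Longest linear sequence:** 8.

**The three steps most likely to fail**

Step 8 carries the most risk. Inner-sphere allyl–allyl coupling at C-3, the Z isomer of the C15=C16 olefin (the C-15 methyl group weakens the preference for H-16 in the olefin plane), protodeboronation and diene formation can all compete.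

Step 6 may suffer from attack of the Grignard reagent on the ester or from direct Suzuki coupling of an alkenyl group. The fallback is a lithiation–borylation; it sets out from 9 and comes back at 13.
- 4-Methylpent-3-en-1-ol and iPr2NCOCl give homoprenyl N,N-diisopropylcarbamate F1.
- s-BuLi and (+)-sparteine in Et2O at −78 °C give the (R)-lithiated carbamate F2.
- Two equivalents of F2 are used. The first deprotonates the hydroxyl group of 9, and the second adds to boron with retention to give the carbamoyloxyalkyl boronate complex F3.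
- On warming with MgBr2, the C-15 alkenyl group of F3 shifts to C-16 with inversion and loss of carbamate, giving 13.

Step 5 may cut the internal trisubstituted olefins or stall. The fallback degrades the terminus stepwise; it sets out from 7 and comes back at 9.
- NBS in aqueous THF gives the terminal bromohydrin F4 (racemic).
- K2CO3 in MeOH closes F4 to the terminal epoxide F5.
- H5IO6 in THF/water cleaves F5 to the C-14 aldehyde F6.
- A boron–Wittig reaction of F6 with 1,1-bis(pinacolboryl)ethane and LiTMP (extra base for the hydroxyl group) at −78 °C gives 9, with the chain trans to boron.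

**Further compounds**
F1 | step 6 | homoprenyl N,N-diisopropylcarbamate | CC(C)=CCCOC(=O)N(C(C)C)C(C)C
F2 | step 6 | (R)-lithiated carbamate | [Li][C@H](CC=C(C)C)OC(=O)N(C(C)C)C(C)C
F3 | step 6 | carbamoyloxyalkyl boronate complex | [Li+].[Li+].[O-]C/C=C(C(=O)OC)\CC/C=C(C)/CC/C=C(C)/CC/C=C(C)/[B-]1([C@H](CC=C(C)C)OC(=O)N(C(C)C)C(C)C)OC(C)(C)C(C)(C)O1
F4 | step 5 | terminal bromohydrin (racemic) | OC/C=C(C(=O)OC)\CC/C=C(C)/CC/C=C(C)/CCC(Br)C(C)(C)O
F5 | step 5 | terminal epoxide (racemic) | OC/C=C(C(=O)OC)\CC/C=C(C)/CC/C=C(C)/CCC1OC1(C)C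
F6 | step 5 | C-14 aldehyde | OC/C=C(C(=O)OC)\CC/C=C(C)/CC/C=C(C)/CCC=O
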